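The runs were computed from invented constants; scatter was added.

17.7 mM·min is the product of [free catalyst] and time at which Sunday's run, as far as its scattered readings tell, had lost half of its substrate, with 53% substrate and 52% product read at 30.0 min, and I call this number the halving dose.

the same everywhere: substrate 0.10 M
- Tuesday's: free catalyst 0.15 mM; run made earlier
- Sunday's: free catalyst 0.59 mM; run made earlier
- north-east: free catalyst 0.20 mM; time 40 min
- south: free catalyst 2.0 mM; time 40 min
- south-east: free catalyst 0.30 mM; time 40 min
- north: free catalyst 0.40 mM; time 40 min
- east: free catalyst 0.61 mM; time 40 min

| run | time / min | product / % | substrate / % |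
|---|---|---|---|
| Tuesday's | 2.50 | 1 | 99 |
| Tuesday's | 4.00 | 4 | 98 |
| Tuesday's | 8.00 | 3 | 93 |
| Tuesday's | 15.0 | 6 | 90 |
| Tuesday's | 30.0 | 16 | 85 |
| Sunday's | 6.00 | 15 | 89 |
| Sunday's | 12.0 | 26 | 78 |
| Sunday's | 15.0 | 28 | 72 |
| Sunday's | 25.0 | 43 | 55 |
| Sunday's | 30.0 | 52 | 53 |

(readings scatter by 1.5 percentage points)

* the flasks by amount of product, in percent of the substrate charged, highest first, at 40 min (north-east / south / south-east / north / east)
* the amount of product, in percent of the substrate charged of the flask you put first, at 40 min
* the amount of product, in percent of the substrate charged of the flask you put last, at 40 min



**Why should one reading serve another flask?** If each equal stretch of dose, meaning [free catalyst] times time, removes the same fraction of substrate, which is pseudo-first-order decay, then nothing needs integrating: one divides the dose by the halving dose and halves that many times. Tuesday's run tests this, since its dose of 4.50 mM·min is a quarter of the halving dose, so 83.8% of the substrate should remain, and that separate flask reads 85% substrate with 16% product.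

**And the new flasks?** They share 40 min and [substrate], so the dose follows [free catalyst], which is highest in south and lowest in north-east. North-east gets 0.452 halvings, so I expect 26.9% product.

**Where is the weak spot?** It is south, with a dose of 80.0 mM·min, or 4.52 halvings, where the product is large and the remainder small, so I reckon the remainder: 4.36% substrate, hence 95.6% product. Yet the lowest substrate reading in either run is 53%, so that remainder is extrapolated far beyond anything read.

The forecast gives south > east > north > south-east > north-east, with 95% for the first flask, 0.64 percentage points below my figure, and 27% for the last, adding: “South lies well beyond the tested catalyst range, so saturation is possible”.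

The flasks give south > east > north > south-east > north-east, from 89.9% down to 26.7%.

    substrate + free catalyst ⇌ catalyst intermediate (K = 14.0 /M, k = 40.0 /M/min)
    catalyst intermediate ⇌ free catalyst + product (K = 1.10 M, k = 1100 /min)

South at 40 min holds 9.90% substrate where the halvings left 4.36%, and at 400 min it still holds 6.09%, more than that reckoned remainder. The same count on the neighbour, south stopped at 15 min, gives a dose of 30.0 mM·min, or 1.69 halvings, so 30.9% substrate and 69.1% product. That flask holds 33.6% substrate and 66.3% product.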